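The retrosynthesis removes the fifteen benzyl ethers, then the three C–H bonds at C2, C3 and C4 of the lower pyran (ring F) to reach a flat 3-galloyloxyflavylium ion, then cuts ring F at C3–C4 and O1–C2 into a ring D salicylaldehyde and an omega-galloyloxyacetophenone, and last cuts the upper C4–ring D bond and the upper C3 ester.
Forward: benzylated (−)-epicatechin is oxidised at C4, galloylated, joined through C4 to the carbon ortho to the hydroxyl of 3,5-dibenzyloxyphenol (the future C8) and ortho-formylated; ring F is then closed as a pyrylium on ring D, reduced in two stages, and the whole is debenzylated.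
Enabling feature: ring F is fused to ring D through C4a and the C8a oxygen, which are ortho to each other, so C4 can come from a formyl group on C4a and O1 from the C8a phenol; the cis C2-aryl/C3-gallate pair is what syn addition of H2 to a planar C2=C3 bond must give.
Stereochemistry: C2 and C3 of the upper unit are bought with (−)-epicatechin; its C4 is set trans to the C3 gallate in the cation coupling; C2 and C3 of the lower unit come from a ligand-controlled syn hydrogenation.

Key step: step 10

Remarks on the chemistry: 3,4,5-tris(benzyloxy)benzoic acid, the perbenzyl ether of gallic acid, is taken as a purchased material. The interflavan bond is read as 4β, trans to the C3 oxygen of the upper unit, as the SMILES encodes.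

Step 1
Reactants: 1 3,4,5-tris(benzyloxy)benzoic acid
Product: 2 3,4,5-tris(benzyloxy)benzoyl chloride
Conditions: (COCl)2, cat. DMF, CH2Cl2, 0 °C to rt
Reagents that add atoms: oxalyl chloride, ClC(=O)C(=O)Cl
Why: Acid chloride formation through the chloroiminium ion from DMF is routine for this acid and leaves aryl benzyl ethers untouched.

Step 2
Reactants: 2 3,4,5-tris(benzyloxy)benzoyl chloride
Product: 3 2-diazo-1-[3,4,5-tris(benzyloxy)phenyl]ethan-1-one
Conditions: CH2N2 (3 equiv), Et2O/THF, 0 °C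
Reagents that add atoms: diazomethane, C=[N+]=[N-]
Why: This is the acylation of diazomethane that opens an Arndt–Eistert sequence, with the excess reagent consuming HCl so that the diazoketone is not converted into the chloroketone.

Step 3
Reactants: 3 2-diazo-1-[3,4,5-tris(benzyloxy)phenyl]ethan-1-one; 1 3,4,5-tris(benzyloxy)benzoic acid
Product: 4 2-oxo-2-[3,4,5-tris(benzyloxy)phenyl]ethyl 3,4,5-tris(benzyloxy)benzoate
Conditions: Rh2(OAc)4 (1 mol %), CH2Cl2, rt, slow addition of 3
Reagents that add atoms: none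
Why: Rhodium-carbenoid O–H insertion into a carboxylic acid is fast and should outrun Wolff rearrangement and arene or C–H insertion, giving the alpha-acyloxy ketone directly.

Step 4
Reactants: 5 (−)-epicatechin
Product: 6 5,7,3',4'-tetra-O-benzyl-(−)-epicatechin
Conditions: BnBr (4.4 equiv), K2CO3, DMF, 0 °C to rt
Reagents that add atoms: benzyl bromide, BrCc1ccccc1
Why: In this Williamson etherification K2CO3 deprotonates only the four phenols, so the secondary C3 hydroxyl stays free and C2 and C3 are not touched.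

Step 5
Reactants: 6 5,7,3',4'-tetra-O-benzyl-(−)-epicatechin
Product: 7 5,7,3',4'-tetra-O-benzyl-4β-(2-ethoxyethoxy)epicatechin
Conditions: DDQ (2 equiv), 2-ethoxyethanol (5 equiv), CH2Cl2, rt
Reagents that add atoms: 2-ethoxyethanol, CCOCCO
Why: DDQ benzylic oxidation removes hydride from C4, activated by the ring A ether oxygens, and the alcohol adds trans to the C3 hydroxyl; the C4 centre is ionised and reset in step 8, so its purity does not matter.

Step 6
Reactants: 7 5,7,3',4'-tetra-O-benzyl-4β-(2-ethoxyethoxy)epicatechin; 2 3,4,5-tris(benzyloxy)benzoyl chloride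
Product: 8 5,7,3',4'-tetra-O-benzyl-4β-(2-ethoxyethoxy)epicatechin 3-O-[3,4,5-tris(benzyloxy)benzoate]
Conditions: 2 (1.5 equiv), Et3N, DMAP, CH2Cl2, rt
Reagents that add atoms: none
Why: DMAP-catalysed acylation of the hindered secondary alcohol proceeds under basic conditions that the C4 ether tolerates, and C3 keeps its configuration because its C–O bond is not broken.

Step 7
Reactants: 9 phloroglucinol
Product: 10 3,5-bis(benzyloxy)phenol
Conditions: BnBr (2.0 equiv), K2CO3, DMF, rt; chromatography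
Reagents that add atoms: benzyl bromide, BrCc1ccccc1
Why: Statistical Williamson dibenzylation of a cheap triphenol should give the diether, separable from the mono- and triethers on silica.

Step 8
Reactants: 8 5,7,3',4'-tetra-O-benzyl-4β-(2-ethoxyethoxy)epicatechin 3-O-[3,4,5-tris(benzyloxy)benzoate]; 10 3,5-bis(benzyloxy)phenol
Product: 11 benzylated epicatechin gallate bearing a 4β-[2-hydroxy-4,6-bis(benzyloxy)phenyl] group
Conditions: 10 (4 equiv), TMSOTf (0.5 equiv), CH2Cl2, −78 to −20 °C
Reagents that add atoms: none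
Why: TMSOTf ionises the C4 ether to the ring A-stabilised benzylic cation, which undergoes Friedel–Crafts alkylation by the excess phenol at the less hindered carbon ortho to its hydroxyl, the arene entering trans to the C3 gallate (which shields the cis face) and so setting the 4β centre.

Step 9
Reactants: 11 benzylated epicatechin gallate bearing a 4β-[2-hydroxy-4,6-bis(benzyloxy)phenyl] group
Product: 12 benzylated epicatechin gallate bearing a 4β-[3-formyl-2-hydroxy-4,6-bis(benzyloxy)phenyl] group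
Conditions: MgCl2, Et3N, (CH2O)n, MeCN, reflux; then 1 M HCl
Reagents that add atoms: paraformaldehyde (as formaldehyde), C=O
Why: In the Casnati–Skattebøl ortho-formylation the magnesium phenoxide delivers formaldehyde to its single free ortho carbon and a second formaldehyde oxidises the benzylic alkoxide, so ring A, which has no free phenol, and the esters should not react.

Step 10
Reactants: 12 benzylated epicatechin gallate bearing a 4β-[3-formyl-2-hydroxy-4,6-bis(benzyloxy)phenyl] group; 4 2-oxo-2-[3,4,5-tris(benzyloxy)phenyl]ethyl 3,4,5-tris(benzyloxy)benzoate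
Product: 15 benzylated epicatechin gallate 4β-linked to C8 of 5,7-bis(benzyloxy)-3-[3,4,5-tris(benzyloxy)benzoyloxy]-2-[3,4,5-tris(benzyloxy)phenyl]chromenylium chloride, via alpha-galloyloxy chalcone 13 (not isolated), via 2-hydroxy-2H-chromene hemiketal 14 (not isolated)
Conditions: 4 (1.5 equiv), dry HCl (g), EtOAc, 0 °C then 4 °C, 48 h; Et2O precipitation
Reagents that add atoms: hydrogen chloride, Cl
Why: HCl enolises ketone 4 and its CH2 carbon (future C3) adds to the protonated formyl carbon of 12 (future C4), and loss of water gives chalcone 13, whose double-bond isomers interconvert in acid. The C8a hydroxyl then adds to the aryl ketone carbonyl (future C2) in a 6-exo-trig hemiketalisation to 14, and loss of a second water aromatises ring F to the pyrylium. The closest known reaction is the Robinson acid condensation of salicylaldehydes with omega-acyloxyacetophenones to 3-acyloxyflavylium salts. No stereocentre is formed, so the step needs only cross-selectivity and one constitution: the aldehyde cannot enolise, ketone 4 has a single enolisable CH2, and the only free phenol is ortho to the formyl group, which fixes the 4-to-8 linkage. The formyl group and then the cationic ring draw electron density from ring D, which disfavours protonation at its C8 and loss of the upper unit, and the aryl benzyl ethers and both gallates should tolerate dry HCl at 0 °C.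

Step 11
Reactants: 15 benzylated epicatechin gallate 4β-linked to C8 of the 3-galloyloxyflavylium chloride
Product: 16 benzylated epicatechin gallate 4β-linked to C8 of 5,7-bis(benzyloxy)-2-[3,4,5-tris(benzyloxy)phenyl]-4H-chromen-3-yl 3,4,5-tris(benzyloxy)benzoate (flav-2-ene enol gallate)
Conditions: Hantzsch ester (1.2 equiv), NaHCO3, CH2Cl2, 0 °C, dark
Reagents that add atoms: none
Why: Hydride transfer from the dihydropyridine to a 2-aryl-1-benzopyrylium ion is a 1,4-reduction at the soft C4 site, away from the C2 end crowded by the aryl group and the upper unit, and the bicarbonate removes HCl so that the enol ether is not protonated and reduced further; no stereocentre is formed.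

Step 12
Reactants: 16 flav-2-ene enol gallate
Product: 17 pentadeca-O-benzyl epicatechin-3-O-gallate-(4β→8)-epigallocatechin-3-O-gallate
Conditions: [Ir(cod)(tBu-PHOX)]BArF (5 mol %), H2 (50 bar), CH2Cl2, rt
Reagents that add atoms: none
Why: Proposed new method: a cationic iridium dihydride with a chiral P,N ligand should bind the electron-rich tetrasubstituted C2=C3 bond of 16 and deliver both hydrogens to one face, which makes the C2 aryl and C3 gallate cis by necessity, while the ligand (the antipode that gives 2R,3R being fixed in a small screen) selects the face. The closest known reactions are the iridium–phosphinooxazoline hydrogenation of 2-aryl-4H-chromenes and of tetrasubstituted alkenes and the rhodium–bisphosphine hydrogenation of enol esters, none yet shown on a 3-acyloxy-4H-chromene, and benzyl ethers are inert to the homogeneous catalyst.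

Step 13
Reactants: 17 pentadeca-O-benzyl epicatechin-3-O-gallate-(4β→8)-epigallocatechin-3-O-gallate
Product: 18 (−)-epicatechin-3-O-gallate-(4β→8)-(−)-epigallocatechin-3-O-gallate
Conditions: H2 (1 atm), Pd(OH)2/C, THF/MeOH/H2O, rt
Reagents that add atoms: none
Why: Hydrogenolysis of the fifteen aryl benzyl ethers under the conditions usual for benzylated galloylated flavan-3-ol oligomers should leave the flavan C2–O1 bonds, both esters and all five stereocentres intact.

Compound list
1 | 3,4,5-tris(benzyloxy)benzoic acid | O=C(O)c1cc(OCc2ccccc2)c(OCc2ccccc2)c(OCc2ccccc2)c1 | starting material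
2 | 3,4,5-tris(benzyloxy)benzoyl chloride | O=C(Cl)c1cc(OCc2ccccc2)c(OCc2ccccc2)c(OCc2ccccc2)c1 | intermediate
3 | 2-diazo-1-[3,4,5-tris(benzyloxy)phenyl]ethan-1-one | [N-]=[N+]=CC(=O)c1cc(OCc2ccccc2)c(OCc2ccccc2)c(OCc2ccccc2)c1 | intermediate
4 | 2-oxo-2-[3,4,5-tris(benzyloxy)phenyl]ethyl 3,4,5-tris(benzyloxy)benzoate | O=C(COC(=O)c1cc(OCc2ccccc2)c(OCc2ccccc2)c(OCc2ccccc2)c1)c1cc(OCc2ccccc2)c(OCc2ccccc2)c(OCc2ccccc2)c1 | intermediate
5 | (−)-epicatechin, (2R,3R) | O[C@@H]1Cc2c(O)cc(O)cc2O[C@@H]1c1ccc(O)c(O)c1 | starting material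
6 | 5,7,3',4'-tetra-O-benzyl-(−)-epicatechin | O[C@@H]1Cc2c(OCc5ccccc5)cc(OCc5ccccc5)cc2O[C@@H]1c4ccc(OCc5ccccc5)c(OCc5ccccc5)c4 | intermediate
7 | 5,7,3',4'-tetra-O-benzyl-4β-(2-ethoxyethoxy)epicatechin (2,3-cis, 3,4-trans) | O[C@@H]1[C@@H](OCCOCC)c2c(OCc5ccccc5)cc(OCc5ccccc5)cc2O[C@@H]1c4ccc(OCc5ccccc5)c(OCc5ccccc5)c4 | intermediate
8 | 5,7,3',4'-tetra-O-benzyl-4β-(2-ethoxyethoxy)epicatechin 3-O-[3,4,5-tris(benzyloxy)benzoate] | O=C(O[C@@H]1[C@@H](OCCOCC)c2c(OCc5ccccc5)cc(OCc5ccccc5)cc2O[C@@H]1c4ccc(OCc5ccccc5)c(OCc5ccccc5)c4)c4cc(OCc5ccccc5)c(OCc5ccccc5)c(OCc5ccccc5)c4 | intermediate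
9 | phloroglucinol | Oc1cc(O)cc(O)c1 | starting material
10 | 3,5-bis(benzyloxy)phenol | Oc1cc(OCc2ccccc2)cc(OCc2ccccc2)c1 | intermediate
11 | benzylated epicatechin gallate with a 4β-[2-hydroxy-4,6-bis(benzyloxy)phenyl] group | O=C(O[C@@H]1[C@@H](c2c(OCc5ccccc5)cc(OCc5ccccc5)cc2O)c2c(OCc5ccccc5)cc(OCc5ccccc5)cc2O[C@@H]1c4ccc(OCc5ccccc5)c(OCc5ccccc5)c4)c4cc(OCc5ccccc5)c(OCc5ccccc5)c(OCc5ccccc5)c4 | intermediate
12 | benzylated epicatechin gallate with a 4β-[3-formyl-2-hydroxy-4,6-bis(benzyloxy)phenyl] group | O=C(O[C@@H]1[C@@H](c2c(OCc5ccccc5)cc(OCc5ccccc5)c(C=O)c2O)c2c(OCc5ccccc5)cc(OCc5ccccc5)cc2O[C@@H]1c4ccc(OCc5ccccc5)c(OCc5ccccc5)c4)c4cc(OCc5ccccc5)c(OCc5ccccc5)c(OCc5ccccc5)c4 | intermediate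
13 | alpha-galloyloxy chalcone on ring D, drawn as the E isomer with ring D cis to the aroyl group (transient, step 10) | O=C(O[C@@H]1[C@@H](c2c(OCc5ccccc5)cc(OCc5ccccc5)c(/C=C(/OC(=O)c4cc(OCc5ccccc5)c(OCc5ccccc5)c(OCc5ccccc5)c4)C(=O)c4cc(OCc5ccccc5)c(OCc5ccccc5)c(OCc5ccccc5)c4)c2O)c2c(OCc5ccccc5)cc(OCc5ccccc5)cc2O[C@@H]1c4ccc(OCc5ccccc5)c(OCc5ccccc5)c4)c4cc(OCc5ccccc5)c(OCc5ccccc5)c(OCc5ccccc5)c4 | intermediate
14 | 2-hydroxy-2H-chromene hemiketal of ring F, C2 configuration undefined (transient, step 10) | O=C(O[C@@H]1[C@@H](c2c(OCc5ccccc5)cc(OCc5ccccc5)c3C=C(OC(=O)c4cc(OCc5ccccc5)c(OCc5ccccc5)c(OCc5ccccc5)c4)C(O)(c4cc(OCc5ccccc5)c(OCc5ccccc5)c(OCc5ccccc5)c4)Oc23)c2c(OCc5ccccc5)cc(OCc5ccccc5)cc2O[C@@H]1c4ccc(OCc5ccccc5)c(OCc5ccccc5)c4)c4cc(OCc5ccccc5)c(OCc5ccccc5)c(OCc5ccccc5)c4 | intermediate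
15 | benzylated epicatechin gallate 4β-linked to C8 of the 3-galloyloxy-5,7,3',4',5'-pentabenzyloxyflavylium chloride | O=C(O[C@@H]1[C@@H](c2c(OCc5ccccc5)cc(OCc5ccccc5)c3cc(OC(=O)c4cc(OCc5ccccc5)c(OCc5ccccc5)c(OCc5ccccc5)c4)c(c4cc(OCc5ccccc5)c(OCc5ccccc5)c(OCc5ccccc5)c4)[o+]c23)c2c(OCc5ccccc5)cc(OCc5ccccc5)cc2O[C@@H]1c4ccc(OCc5ccccc5)c(OCc5ccccc5)c4)c4cc(OCc5ccccc5)c(OCc5ccccc5)c(OCc5ccccc5)c4.[Cl-] | intermediate
16 | flav-2-ene (4H-chromene) enol gallate of the lower unit, 4β-linked through C8 to benzylated epicatechin gallate | O=C(O[C@@H]1[C@@H](c2c(OCc5ccccc5)cc(OCc5ccccc5)c3c2OC(c4cc(OCc5ccccc5)c(OCc5ccccc5)c(OCc5ccccc5)c4)=C(OC(=O)c4cc(OCc5ccccc5)c(OCc5ccccc5)c(OCc5ccccc5)c4)C3)c2c(OCc5ccccc5)cc(OCc5ccccc5)cc2O[C@@H]1c4ccc(OCc5ccccc5)c(OCc5ccccc5)c4)c4cc(OCc5ccccc5)c(OCc5ccccc5)c(OCc5ccccc5)c4 | intermediate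
17 | pentadeca-O-benzyl epicatechin-3-O-gallate-(4β→8)-epigallocatechin-3-O-gallate, lower unit 2R,3R (cis) | O=C(O[C@@H]1[C@@H](c2c(OCc5ccccc5)cc(OCc5ccccc5)c3c2O[C@H](c4cc(OCc5ccccc5)c(OCc5ccccc5)c(OCc5ccccc5)c4)[C@H](OC(=O)c4cc(OCc5ccccc5)c(OCc5ccccc5)c(OCc5ccccc5)c4)C3)c2c(OCc5ccccc5)cc(OCc5ccccc5)cc2O[C@@H]1c4ccc(OCc5ccccc5)c(OCc5ccccc5)c4)c4cc(OCc5ccccc5)c(OCc5ccccc5)c(OCc5ccccc5)c4 | intermediate
18 | (−)-epicatechin-3-O-gallate-(4β→8)-(−)-epigallocatechin-3-O-gallate | O=C(O[C@@H]1[C@@H](c2c(O)cc(O)c3c2O[C@H](c2cc(O)c(O)c(O)c2)[C@H](OC(=O)c2cc(O)c(O)c(O)c2)C3)c2c(O)cc(O)cc2O[C@@H]1c1ccc(O)c(O)c1)c1cc(O)c(O)c(O)c1 | target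

Total step count: 13.
Longest linear sequence: 9 steps (steps 4, 5, 6, 8, 9, 10, 11, 12 and 13, from (−)-epicatechin 5).

Steps most likely to fail

Step 12. The catalyst may not turn over at the crowded tetrasubstituted alkene, may give poor facial selectivity against the bias of the upper unit, or may isomerise the enol ether through acidic iridium hydrides. The fallback uses known reactions and sets C3 by ketone reduction instead of alkene hydrogenation. It sets out from 16: the activated enol ester is cleaved ahead of the hindered alkyl gallate (K2CO3, MeOH/THF, 0 °C, argon) to give the flavan-3-one F1, whose C2 epimerises freely through its enol. Noyori-type transfer hydrogenation under dynamic kinetic resolution (RuCl(p-cymene)(TsDPEN) of the required handedness, HCO2H/Et3N) should then give the cis (2R,3R)-flavan-3-ol F2. Esterification of F2 with acid chloride 2 (Et3N, DMAP, CH2Cl2) comes back to the route at 17.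

Step 10. Dry acid may fragment the interflavan bond or remove benzyl groups before ring F closes, or the phenol flanked by the upper unit may fail to close onto the ketone. The fallback gives up the annulation and forms the 4-to-8 bond last, with the lower stereocentres bought. It sets out from 8: commercial (−)-epigallocatechin F3 is benzylated on its five phenols (BnBr, K2CO3, DMF) to penta-O-benzylepigallocatechin F4, which is esterified with 2 (Et3N, DMAP) to octa-O-benzylepigallocatechin gallate F5. F5 in excess is alkylated at C8 by the cation from 8 (TMSOTf, CH2Cl2, −78 °C), which comes back to the route at 17.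

Step 8. The cation may attack the carbon para to the hydroxyl, between the two benzyloxy groups, or alkylate the phenol twice. The fallback removes the regiochemical choice from the C–C bond formation. It sets out from 8: the C4 cation is captured with phloroglucinol 9 itself (BF3·OEt2, dioxane/CH2Cl2), whose three ring carbons are equivalent, to give the 4β-(2,4,6-trihydroxyphenyl) adduct F6. Benzylation with two equivalents of BnBr (K2CO3, DMF) should take the unhindered para hydroxyl first and then one of the two equivalent ortho hydroxyls, coming back to the route at 11.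

Further compounds
F1 | step 12 | flavan-3-one of the lower unit (C2 epimers), 4β-linked through C8 to benzylated epicatechin gallate | O=C(O[C@@H]1[C@@H](c2c(OCc5ccccc5)cc(OCc5ccccc5)c3c2OC(c4cc(OCc5ccccc5)c(OCc5ccccc5)c(OCc5ccccc5)c4)C(=O)C3)c2c(OCc5ccccc5)cc(OCc5ccccc5)cc2O[C@@H]1c4ccc(OCc5ccccc5)c(OCc5ccccc5)c4)c4cc(OCc5ccccc5)c(OCc5ccccc5)c(OCc5ccccc5)c4
F2 | step 12 | cis (2R,3R)-flavan-3-ol of the lower unit, 4β-linked through C8 to benzylated epicatechin gallate | O=C(O[C@@H]1[C@@H](c2c(OCc5ccccc5)cc(OCc5ccccc5)c3c2O[C@H](c4cc(OCc5ccccc5)c(OCc5ccccc5)c(OCc5ccccc5)c4)[C@H](O)C3)c2c(OCc5ccccc5)cc(OCc5ccccc5)cc2O[C@@H]1c4ccc(OCc5ccccc5)c(OCc5ccccc5)c4)c4cc(OCc5ccccc5)c(OCc5ccccc5)c(OCc5ccccc5)c4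
F3 | step 10 | (−)-epigallocatechin | O[C@@H]1Cc2c(O)cc(O)cc2O[C@@H]1c1cc(O)c(O)c(O)c1
F4 | step 10 | 5,7,3',4',5'-penta-O-benzyl-(−)-epigallocatechin | O[C@@H]1Cc2c(OCc5ccccc5)cc(OCc5ccccc5)cc2O[C@@H]1c4cc(OCc5ccccc5)c(OCc5ccccc5)c(OCc5ccccc5)c4
F5 | step 10 | octa-O-benzyl-(−)-epigallocatechin 3-O-gallate | O=C(O[C@@H]1Cc2c(OCc5ccccc5)cc(OCc5ccccc5)cc2O[C@@H]1c4cc(OCc5ccccc5)c(OCc5ccccc5)c(OCc5ccccc5)c4)c4cc(OCc5ccccc5)c(OCc5ccccc5)c(OCc5ccccc5)c4
F6 | step 8 | benzylated epicatechin gallate with a 4β-(2,4,6-trihydroxyphenyl) group | O=C(O[C@@H]1[C@@H](c2c(O)cc(O)cc2O)c2c(OCc5ccccc5)cc(OCc5ccccc5)cc2O[C@@H]1c4ccc(OCc5ccccc5)c(OCc5ccccc5)c4)c4cc(OCc5ccccc5)c(OCc5ccccc5)c(OCc5ccccc5)c4
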